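Labdane numbering is used throughout: ring A = C1–C5/C10, ring B = C5–C10, C17 = carboxyl carbon on C8, C11–C16 = side chain and lactone.

**Retrosynthetic overview**
- 21 ⇒ 18: the lactone ring is bought closed as 19, joined at C12=C13 by cross metathesis, and the alkene is then moved into the ring. 18 ⇒ 17 (C17 from CO) ⇒ 13 (ester from 14) ⇒ 11 (O onto C6 and H onto C5, both from the α face).
- Key disconnection C9–C10: 11 ⇒ β-keto δ-lactone 8. Its ring O–C6–C7–C8(=O)–C9–C(=O) is temporary and not in the target. A ring-contracting Carroll rearrangement trades it for ring B and expels its O–C=O unit as CO2. 8 ⇒ 1 + 2 + 7.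
- Enabling feature: in ring B, quaternary C10 and oxygen-bearing C6 flank C5, so C6–O is the allylic end of a C5=C10 alkene of ring A. C8, which later carries C17, is 1,3 to C6 and next to C9, so a C8 ketone makes C6–O an aldol oxygen, acidifies C9 and lets the extra carboxyl carbon leave.
- Ring order: ring A (bought in 1), temporary lactone (step 2), ring B (step 4). The butyrolactone ring arrives closed, so no ring is closed after step 4.

Key step: step 4

Assumption: the facial sense of the (S)-BINOL/Ti(OiPr)4 aldol is taken by analogy with other enals (the antipodal ligand would be used if it proved opposite); 2, 7, 14 and 19 are purchased.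

Step 1
Reactants: 1 β-cyclocitral (2,6,6-trimethylcyclohex-1-ene-1-carbaldehyde); 2 1-methoxy-1,3-bis(trimethylsilyloxy)buta-1,3-diene
Product: 4 methyl (5S)-5-hydroxy-3-oxo-5-(2,6,6-trimethylcyclohex-1-en-1-yl)pentanoate, via bis-silyl aldol adduct 3 (not isolated)
Conditions: Ti(OiPr)4 (10 mol %), (S)-BINOL (10 mol %), 4 Å MS, THF, −78 °C → rt; then 1 M HCl, THF, 0 °C
Reagents that add atoms: none
Why: Catalytic enantioselective vinylogous Mukaiyama aldol addition, in which the terminal carbon of the bis-silyl dienolate attacks the titanium-BINOLate-bound aldehyde on the face left open by the ligand and so sets C6 as S, while the non-enolisable hindered enal can react only at its carbonyl carbon.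

Step 2
Reactants: 4 methyl (5S)-5-hydroxy-3-oxo-5-(2,6,6-trimethylcyclohex-1-en-1-yl)pentanoate
Product: 6 (6S)-4-hydroxy-6-(2,6,6-trimethylcyclohex-1-en-1-yl)-5,6-dihydro-2H-pyran-2-one, via potassium pyranolate 5 (not isolated)
Conditions: K2CO3 (1.5 equiv), MeOH, rt; then 1 M HCl, 0 °C, to pH 3
Reagents that add atoms: none
Why: Base-induced lactonisation (intramolecular transesterification) is driven by formation of the stabilised vinylogous carboxylate 5, and C6 keeps its configuration because its C–O bond is not broken.

Step 3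
Reactants: 6 (6S)-4-hydroxy-6-(2,6,6-trimethylcyclohex-1-en-1-yl)-5,6-dihydro-2H-pyran-2-one; 7 allyl methyl carbonate
Product: 8 (6S)-3-allyl-4-hydroxy-6-(2,6,6-trimethylcyclohex-1-en-1-yl)-5,6-dihydro-2H-pyran-2-one
Conditions: Pd(PPh3)4 (3 mol %), THF, rt
Reagents that add atoms: none
Why: Neutral Tsuji–Trost allylation, in which the methoxide released from the carbonate deprotonates 6 and the soft carbon between the two carbonyl groups (future C9) is allylated, any O-allyl product re-entering the π-allyl manifold and the tetrasubstituted alkene next to C6 shielding the lactone C–O bond from zerovalent palladium.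

Step 4
Reactants: 8 (6S)-3-allyl-4-hydroxy-6-(2,6,6-trimethylcyclohex-1-en-1-yl)-5,6-dihydro-2H-pyran-2-one
Product: 11 9β-allyl-4,4,10β-trimethyldecal-5-en-8-one (labdane numbering; 9α-H), via ketene hemiacetal tautomer 9 (not isolated), via β-keto acid 10 (not isolated)
Conditions: o-xylene (0.02 M), 140 °C, Ar, silylated glassware
Reagents that add atoms: none
Why: Proposed new method: heating shifts 8 to its minor acyl ketene hemiacetal tautomer 9, in which C9=C(OH)–O–C6–C5=C10 is an allyl vinyl ether, and a concerted suprafacial [3,3] shift forms C9–C10 while the allylic C6–O bond breaks; the β-keto acid 10 then loses CO2 through its hydrogen-bonded six-membered transition state. The closest known reaction types are the Carroll rearrangement of open-chain allyl β-keto esters and the ring-contracting ester enolate Claisen rearrangement of 6-alkenyl δ-lactones, and only their union in a cyclic β-keto lactone lacks precedent. Ring B (C5–C10) closes by exchange of the six-membered lactone for a six-membered carbocycle through a boat-shaped, bicyclo[2.2.2]octane-like transition state enforced by the C7–C8 bridge. C10 is controlled by C6, because the new bond must form on the alkene face from which the oxygen departs and C7 must end cis to C10 on the new C5=C6 bond, so the 6S lactone gives C10 with its methyl group β; C9 is set afterwards by protonation of the enol left by decarboxylation and, being α to the ketone, settles with the allyl group equatorial (β). The step needs periselectivity over ionisation or β-elimination of the allylic carboxylate and regioselectivity for C10 over C6; the first is served by the neutral, non-polar, dilute medium and the enolised C8 carbonyl group, the second by the fact that attack at C6 would give a cyclobutane.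

Step 5
Reactants: 11 9β-allyl-4,4,10β-trimethyldecal-5-en-8-one
Product: 12 9β-allyl-5α,6α-epoxy-4,4,10β-trimethyldecalin-8-one
Conditions: DMDO (1.05 equiv), acetone/CH2Cl2, −20 °C
Reagents that add atoms: dimethyldioxirane CC1(C)OO1
Why: Neutral dioxirane epoxidation picks the electron-rich trisubstituted C5=C6 alkene over the terminal allyl group and approaches from the α face, opposite the axial methyl groups on C10 and C4, so the oxygen returns to C6 in the configuration of the target.

Step 6
Reactants: 12 9β-allyl-5α,6α-epoxy-4,4,10β-trimethyldecalin-8-one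
Product: 13 9β-allyl-6α-hydroxy-4,4,10β-trimethyl-trans-decalin-8-one (5α-H; 9α-H)
Conditions: Cp2TiCl2 (15 mol %), Mn dust, 2,4,6-collidine·HCl, 1,4-cyclohexadiene, THF, rt
Reagents that add atoms: none
Why: Titanocene-catalysed reductive epoxide opening, in which electron transfer from Cp2TiCl (trivalent titanium) cleaves the C5–O bond to the tertiary C5 radical and keeps the C6–O bond, and hydrogen-atom transfer to the less hindered α face gives the trans-decalin with 5α-H while the allyl group on epimerisable C9 rests equatorial.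

Step 7
Reactants: 13 9β-allyl-6α-hydroxy-4,4,10β-trimethyl-trans-decalin-8-one; 14 (R)-2-methylbutanoic acid
Product: 15 9β-allyl-4,4,10β-trimethyl-8-oxo-trans-decalin-6α-yl (R)-2-methylbutanoate
Conditions: DCC, DMAP (10 mol %), CH2Cl2, 0 °C → rt
Reagents that add atoms: none
Why: Steglich esterification of the equatorial C6 alcohol forms only the O–acyl bond, so neither C6 nor the α-carbon of the acid is disturbed under the cold, weakly basic conditions.

Step 8
Reactants: 15 9β-allyl-4,4,10β-trimethyl-8-oxo-trans-decalin-6α-yl (R)-2-methylbutanoate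
Product: 17 9β-allyl-4,4,10β-trimethyl-8-(trifluoromethylsulfonyloxy)-trans-decal-7-en-6α-yl (R)-2-methylbutanoate, via potassium enolate 16 (not isolated)
Conditions: KHMDS (1.1 equiv) added to 15 + N-(5-chloropyridin-2-yl)bis(trifluoromethanesulfonimide), THF, −78 °C
Reagents that add atoms: N-(5-chloropyridin-2-yl)bis(trifluoromethanesulfonimide) O=S(=O)(N(c1ccc(Cl)cn1)S(=O)(=O)C(F)(F)F)C(F)(F)F
Why: Kinetic enolisation and O-triflation with internal quench, in which the bulky amide takes a proton from the C7 methylene group rather than the tertiary C9–H next to quaternary C10, and the equatorial C6 ester lies near the nodal plane of the enolate so that β-elimination is slow at −78 °C.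

Step 9
Reactants: 17 9β-allyl-4,4,10β-trimethyl-8-(trifluoromethylsulfonyloxy)-trans-decal-7-en-6α-yl (R)-2-methylbutanoate
Product: 18 9β-allyl-6α-[(R)-2-methylbutanoyloxy]-4,4,10β-trimethyl-trans-decal-7-ene-8-carboxylic acid
Conditions: Pd(OAc)2 (5 mol %), dppf (6 mol %), CO (1 atm), H2O, Et3N, DMF, 50 °C; acidic work-up
Reagents that add atoms: carbon monoxide [C-]#[O+]; water O
Why: Palladium-catalysed hydroxycarbonylation of an enol triflate (oxidative addition, CO insertion, hydrolysis of the acylpalladium species) puts the C17 carboxyl group on C8 with the C7=C8 double bond fixed in place and touches no stereocentre.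

Step 10
Reactants: 18 9β-allyl-6α-[(R)-2-methylbutanoyloxy]-4,4,10β-trimethyl-trans-decal-7-ene-8-carboxylic acid; 19 α-methylene-γ-butyrolactone
Product: 20 (12E)-6α-[(R)-2-methylbutanoyloxy]labda-7,12-dien-16,15-olid-17-oic acid
Conditions: second-generation Hoveyda–Grubbs catalyst RuCl2(H2IMes)(=CH-C6H4-2-OiPr) (5 mol %), 2,6-dichloro-1,4-benzoquinone (10 mol %), 19 (3 equiv), CH2Cl2, 40 °C
Reagents that add atoms: none
Why: Olefin cross metathesis between the terminal alkene of 18 and the 1,1-disubstituted, slowly homodimerising alkene of 19 joins C12 to C13 of the ready-made lactone ring, the quinone suppressing ruthenium hydride isomerisation of 19 and the trisubstituted C7=C8 enoate being inert.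

Step 11
Reactants: 20 (12E)-6α-[(R)-2-methylbutanoyloxy]labda-7,12-dien-16,15-olid-17-oic acid
Product: 21 6α-[(R)-2-methylbutanoyloxy]labda-7,13-dien-16,15-olid-17-oic acid (CNP0150853.1)
Conditions: RhCl3·3H2O (5 mol %), EtOH, 75 °C
Reagents that add atoms: none
Why: Rhodium hydride addition–elimination moves the exocyclic C12=C13 double bond into the ring (the exo-to-endo isomerisation known for 2-alkylidene cyclopentanones and lactones), the endocyclic butenolide being the more stable conjugated isomer, and no stereocentre is touched.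

**Compound list**
1 | β-cyclocitral | O=CC1=C(C)CCCC1(C)C | starting material
2 | 1-methoxy-1,3-bis(trimethylsilyloxy)buta-1,3-diene | COC(O[Si](C)(C)C)=CC(=C)O[Si](C)(C)C | starting material
3 | methyl (5S)-3,5-bis(trimethylsilyloxy)-5-(2,6,6-trimethylcyclohex-1-en-1-yl)pent-2-enoate | COC(=O)C=C(O[Si](C)(C)C)C[C@H](O[Si](C)(C)C)C1=C(C)CCCC1(C)C | intermediate
4 | methyl (5S)-5-hydroxy-3-oxo-5-(2,6,6-trimethylcyclohex-1-en-1-yl)pentanoate | COC(=O)CC(=O)C[C@H](O)C1=C(C)CCCC1(C)C | intermediate
5 | potassium (6S)-2-oxo-6-(2,6,6-trimethylcyclohex-1-en-1-yl)-5,6-dihydro-2H-pyran-4-olate | O=C1C=C([O-])C[C@@H](C2=C(C)CCCC2(C)C)O1.[K+] | intermediate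
6 | (6S)-4-hydroxy-6-(2,6,6-trimethylcyclohex-1-en-1-yl)-5,6-dihydro-2H-pyran-2-one | O=C1C=C(O)C[C@@H](C2=C(C)CCCC2(C)C)O1 | intermediate
7 | allyl methyl carbonate | C=CCOC(=O)OC | starting material
8 | (6S)-3-allyl-4-hydroxy-6-(2,6,6-trimethylcyclohex-1-en-1-yl)-5,6-dihydro-2H-pyran-2-one | O=C1C(CC=C)=C(O)C[C@@H](C2=C(C)CCCC2(C)C)O1 | intermediate
9 | (2S)-5-allyl-6-hydroxy-2-(2,6,6-trimethylcyclohex-1-en-1-yl)-2,3-dihydro-4H-pyran-4-one | OC1=C(CC=C)C(=O)C[C@@H](C2=C(C)CCCC2(C)C)O1 | intermediate
10 | 9β-allyl-4,4,10β-trimethyl-8-oxodecal-5-ene-9α-carboxylic acid | OC(=O)[C@]1(CC=C)C(=O)CC=C2C(C)(C)CCC[C@@]21C | intermediate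
11 | 9β-allyl-4,4,10β-trimethyldecal-5-en-8-one (9α-H) | O=C1CC=C2C(C)(C)CCC[C@]2(C)[C@H]1CC=C | intermediate
12 | 9β-allyl-5α,6α-epoxy-4,4,10β-trimethyldecalin-8-one | O=C1C[C@@H]2O[C@@]23C(C)(C)CCC[C@]3(C)[C@H]1CC=C | intermediate
13 | 9β-allyl-6α-hydroxy-4,4,10β-trimethyl-trans-decalin-8-one | O[C@H]1CC(=O)[C@H](CC=C)[C@@]2(C)CCCC(C)(C)[C@H]12 | intermediate
14 | (R)-2-methylbutanoic acid | CC[C@@H](C)C(=O)O | starting material
15 | 9β-allyl-4,4,10β-trimethyl-8-oxo-trans-decalin-6α-yl (R)-2-methylbutanoate | CC[C@@H](C)C(=O)O[C@H]1CC(=O)[C@H](CC=C)[C@@]2(C)CCCC(C)(C)[C@H]12 | intermediate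
16 | potassium C7=C8 enolate of 15 | CC[C@@H](C)C(=O)O[C@H]1C=C([O-])[C@H](CC=C)[C@@]2(C)CCCC(C)(C)[C@H]12.[K+] | intermediate
17 | 9β-allyl-4,4,10β-trimethyl-8-(trifluoromethylsulfonyloxy)-trans-decal-7-en-6α-yl (R)-2-methylbutanoate | CC[C@@H](C)C(=O)O[C@H]1C=C(OS(=O)(=O)C(F)(F)F)[C@H](CC=C)[C@@]2(C)CCCC(C)(C)[C@H]12 | intermediate
18 | 9β-allyl-6α-[(R)-2-methylbutanoyloxy]-4,4,10β-trimethyl-trans-decal-7-ene-8-carboxylic acid | CC[C@@H](C)C(=O)O[C@H]1C=C(C(=O)O)[C@H](CC=C)[C@@]2(C)CCCC(C)(C)[C@H]12 | intermediate
19 | α-methylene-γ-butyrolactone | C=C1CCOC1=O | starting material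
20 | (12E)-6α-[(R)-2-methylbutanoyloxy]labda-7,12-dien-16,15-olid-17-oic acid | CC[C@@H](C)C(=O)O[C@H]1C=C(C(=O)O)[C@H](C/C=C3/C(=O)OCC3)[C@@]2(C)CCCC(C)(C)[C@H]12 | intermediate
21 | 6α-[(R)-2-methylbutanoyloxy]labda-7,13-dien-16,15-olid-17-oic acid | CC[C@@H](C)C(=O)O[C@H]1C=C(C(=O)O)[C@H](CCC2=CCOC2=O)[C@@]2(C)CCCC(C)(C)[C@H]12 | target

Total step count: 11. Longest linear sequence: 11 steps (1 → 21).

**Steps most likely to fail**

First, step 4. Heterolysis of the doubly activated allylic C6–O bond may run ahead of C–C bond formation. That would erode the transfer of chirality, or divert the material into β-elimination and decarboxylation of the opened chain.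
- The fallback sets out from 4 and comes back at 11, using only documented chemistry.
- The C8 carbonyl group of 4 is masked with 1,2-bis(trimethylsilyloxy)ethane and catalytic TMSOTf, and the hydroxy ester is closed with catalytic K2CO3 in MeOH to give ketal lactone F1.
- LDA and allyl bromide give allyl ketal lactone F2.
- LDA/TBSCl followed by heating in toluene effects the established Ireland–Claisen ring contraction of a 6-alkenyl δ-lactone silyl ketene acetal to ketal acid F3.
- Aqueous acid removes the ketal, which regenerates 10, and decarboxylation leads to 11.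

Second, step 8. β-Elimination of the C6 carboxylate from the enolate, or enolisation towards C9, may compete with O-triflation.
- The fallback sets out from 13 and comes back at 17, changing the order of events so that a poor leaving group sits on C6 during enolisation.
- TESOTf/2,6-lutidine gives TES ether ketone F4.
- KHMDS and the same triflimide give TES enol triflate F5.
- HF·pyridine frees hydroxy enol triflate F6, and Steglich esterification with 14 gives 17.

Third, step 11. The alkene migration may stall or be unselective, and the allylic ester may solvolyse in hot ethanol.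
- The fallback sets out from 18 and comes back at 21. It avoids both the alkylidene lactone and any alkene shift in the lactone.
- Second-generation Grubbs catalyst RuCl2(H2IMes)(PCy3)(=CHPh) in hot MeOH moves the allyl double bond by one position to give propenyl acid F7.
- Ethenolysis (ethylene, second-generation Hoveyda–Grubbs catalyst) cuts it to vinyl acid F8.
- Hydroboration with 9-BBN is followed by B-alkyl Suzuki–Miyaura coupling with bought 3-bromofuran-2(5H)-one (PdCl2(dppf), AsPh3, Cs2CO3, DMF/H2O). This joins C12 to C13 of the finished butenolide and gives 21.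

**Further compounds**
F1 | step 4 | ketal lactone | O=C1CC2(OCCO2)C[C@@H](C3=C(C)CCCC3(C)C)O1
F2 | step 4 | allyl ketal lactone | O=C1C(CC=C)C2(OCCO2)C[C@@H](C3=C(C)CCCC3(C)C)O1
F3 | step 4 | ketal acid | OC(=O)[C@]1(CC=C)C2(OCCO2)CC=C3C(C)(C)CCC[C@@]31C
F4 | step 8 | TES ether ketone | CC[Si](CC)(CC)O[C@H]1CC(=O)[C@H](CC=C)[C@@]2(C)CCCC(C)(C)[C@H]12
F5 | step 8 | TES enol triflate | CC[Si](CC)(CC)O[C@H]1C=C(OS(=O)(=O)C(F)(F)F)[C@H](CC=C)[C@@]2(C)CCCC(C)(C)[C@H]12
F6 | step 8 | hydroxy enol triflate | O[C@H]1C=C(OS(=O)(=O)C(F)(F)F)[C@H](CC=C)[C@@]2(C)CCCC(C)(C)[C@H]12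
F7 | step 11 | propenyl acid | CC[C@@H](C)C(=O)O[C@H]1C=C(C(=O)O)[C@H](/C=C/C)[C@@]2(C)CCCC(C)(C)[C@H]12
F8 | step 11 | vinyl acid | CC[C@@H](C)C(=O)O[C@H]1C=C(C(=O)O)[C@H](C=C)[C@@]2(C)CCCC(C)(C)[C@H]12
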